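All runs were generated by integration for an exercise; the scatter is artificial.

The time of reading is 10 h, so ask of each flask how many lifetimes of the substrate have passed by then. If s is the fraction of the charged substrate still there, the lifetime count L is the natural logarithm of the reciprocal of s. In a pseudo-first-order decay this count is the time over the lifetime, and the fraction reacted is one minus s.

the same everywhere: substrate 0.50 M; free catalyst 2.5 mM

| run | partner | remark | time |
|---|---|---|---|
| dusk | 0.34 M | run made earlier |  |
| spring | 1.7 M | run made earlier |  |
| cedar | 0.600 M |  | 10 h |
| birch | 0.300 M |  | 10 h |
| elm | 1.20 M |  | 10 h |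

| run | time / h | substrate / % | target / % |
|---|---|---|---|
| dusk | 0.667 | 92.7 | 3.2 |
| dusk | 2.00 | 81.2 | 8.4 |
| dusk | 4.00 | 63.4 | 15.8 |
| dusk | 5.00 | 55.5 | 19.6 |
| dusk | 8.00 | 36.3 | 25.3 |
| dusk | 10.0 | 27.3 | 29.3 |
| spring | 1.50 | 66.7 | 15.8 |
| spring | 3.00 | 38.0 | 30.3 |
| spring | 5.00 | 16.6 | 45.9 |
| spring | 6.00 | 11.5 | 50.8 |
| spring | 8.00 | 6.2 | 60.2 |
| spring | 10.0 | 3.5 | 64.8 |

(readings scatter by 0.5 percentage points)

- part of the substrate that has reacted at the end, cedar
- part of the substrate that has reacted at the end, birch
- part of the substrate that has reacted at the end, elm
- what raising the concentration of partner from its lowest to its highest value here does to the part of the substrate that has reacted (changes below 5 percentage points count as none) (it rises / it falls / no change)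

- in percentages every species weighs as the substrate in it: one side product counts as two
- for by-product the idle adduct is counted in
- on the list of suspects stand: substrate + target -> side product; substrate + free catalyst -> catalyst intermediate A; catalyst intermediate B -> catalyst intermediate C; catalyst intermediate C -> by-product + catalyst intermediate D; substrate + by-product <-> idle adduct; partner + catalyst intermediate A <-> catalyst intermediate B; catalyst intermediate D <-> free catalyst + target
- what has gone from substrate into another species counts as reacted, even if it can come back

Begin with the last readings of the two earlier runs:

dusk: L = 1.30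
spring: L = 3.35

Spring holds 5.00 times the partner of dusk, but its count is 2.58 times as large, so the count bends as partner grows. A simple curve that bends has a ceiling:

L = ceiling × partner / (partner + H)

Putting both runs through it gives H = 1.11 M, the mid-count partner, the charge at which the count at this reading time stands at 0.5 of its ceiling. The ceiling is 5.55. Now the three flasks follow:

birch: L = 1.18, reacted 69.2%
cedar: L = 1.94, reacted 85.7%
elm: L = 2.88, reacted 94.4%

From birch to elm I therefore expect a rise of 25 percentage points, which is beyond the margin of 5 points.

The weak link is a curve drawn through two points at one time. So repeat it with the readings at 5.00 h, where dusk has L = 0.589 and spring L = 1.80. The mid-count partner comes out at 1.79 M, larger than before, so the value read moves with the reading time. The curve for this reading time puts birch at L = 0.529. Birch stands close to dusk, so multiply by the growth of dusk between the two readings, 2.21. This gives L = 1.17, or 69.0% reacted. Both birch figures lean on the same dusk readings, so this is no independent check; it shows that my birch figure moves little when the curve changes, and I keep it.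

The forecast gave 86% for cedar, 68% for birch, a little below mine, and 94% for elm, and for the trend it rises, holding that “the rate rises with partner but saturates”.

The flasks give 89.6% in cedar, 67.7% in birch and 95.3% in elm; from the lowest charge of partner to the highest, the part reacted changes by 28 points: it rises. At 10.0 h, catalyst intermediate A holds 82.5% of the catalyst in birch and 15.8% in elm.

    substrate + target → side product (k = 0.196 L mol⁻¹ h⁻¹)
    substrate + free catalyst → catalyst intermediate A (k = 568 L mol⁻¹ h⁻¹)
    catalyst intermediate B → catalyst intermediate C (k = 4630 h⁻¹)
    catalyst intermediate C → by-product + catalyst intermediate D (k = 3830 h⁻¹)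
    substrate + by-product ⇌ idle adduct, settled at all times (K = 16.9 L mol⁻¹)
    partner + catalyst intermediate A ⇌ catalyst intermediate B (K = 27.0 L mol⁻¹, k = 43.1 L mol⁻¹ h⁻¹)
    catalyst intermediate D ⇌ free catalyst + target (K = 0.518 M, k = 41.8 h⁻¹)

Birch's result is a count of 1.13, beside the 1.18 reckoned with 1.11 M. The same 1.11 M puts a birch flask charged with 0.75 M of partner at L = 2.23, or 89.2% reacted, and that flask stands at 92.5%.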